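## Structural features

22 is a stilbenoid trimer made of two trans-2,3-diaryl-2,3-dihydrobenzofurans that share no atom and are joined by a single bond from C3 of the first unit to C6′ of ring M of the second. The first unit (O1, C2, C3 fused to ring A) carries ring P (4-hydroxyphenyl) on C2, a hydroxyl on C4 and an (E)-4-hydroxystyryl group (ring S) on C6. The second carries a 2,4-dihydroxyphenyl ring on C2′, a 3,5-dihydroxyphenyl ring on C3′ and a hydroxyl on C4′. The four stereocentres form two adjacent pairs, C2/C3 and C2′/C3′, all R and each pair trans; ring M insulates the pairs from each other, so each needs its own source of absolute configuration. The fragile features are the eight phenols and the electron-rich stilbene (oxidation, acid) and the two benzylic C2–O bonds, which ionise under acid because their aryl groups carry para oxygen (at C2′ also ortho oxygen); this lability lets a cis pair be corrected to trans but threatens the late stages. The real difficulty is to annulate the dihydrofuran onto ring A with C3 on the ring carbon that lies between two oxygenated positions (C3a between C4–O and C7a–O1) and trans to C2, in a molecule that already holds an acid-labile pair. The key step uses this 1,2,3-pattern of ring A: it is what remains when a 3-alkoxyaryne accepts an oxygen nucleophile at its remote terminus (C7a) and a carbon electrophile at the terminus beside the alkoxy group (C3a).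

## Logic of the disconnections

22 to 21: the seven O–CH3 bonds are cut last. Methyl ethers survive every earlier reagent (Grignard, carbene, fluoride, peracid, palladium). The forward step must cleave seven ethers without irreversibly ionising the C2–O1 and C2′–O1′ bonds.

21 to 19 and 20: the C6–vinyl bond is cut. The oxidation-sensitive stilbene is thereby kept out of the molecule until the peracid step is over. The forward coupling has only one C–Br bond to address and must keep the (E) geometry; an alkenylboron partner is preferred to a styrene because it cannot give the 1,1-diarylethene isomer.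

19 to 17 (through 18): the ring P C–O bond is exchanged for a C–C(=O)CH3 bond. Ring P has to be electron-poor during the key step and electron-rich in the product. The demand is a peracid oxidation that takes the ketone and spares the dimethoxyarenes.

17 to 13 and 16: O1–C7a and C3–C3a are cut, which removes the whole ring A heterocycle in one operation and leaves an oxirane and an aryne precursor. The forward step must place oxygen on C7a (secured by the methoxy group of 16), open the oxirane at C3–O and not at C2–O, and close trans. The ring M aryl is attached to C3 through C6′, meta to both its oxygens, so it offers no cation stabilisation; the discrimination therefore rests on the acetyl group alone and is judged adequate but moderate. Other masks were weighed and rejected: an aryl sulfonate is a weaker acceptor because its oxygen still donates, a boronate becomes a donor once fluoride binds to it, and a nitro group has no mild route to hydroxyl. The constitution of 13 is therefore kept; what is improved is its defined (2S,3S) configuration, its access and the reaction medium.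

16 to 14: the C5–Br bond is cut. 14 is purchasable and has only one C–H without an ortho neighbour, so sterically controlled borylation followed by bromodeboronation replaces a multi-step directed-metalation sequence on a bromoarene.

13 to 12: the two oxirane C–O bonds are cut. The (2S,3S) oxirane needs the ketone catalyst of the L-fructose series; the usual D-fructose-derived ketone gives (R,R) oxiranes from (E)-stilbenes and would lead to the mirror-image C2/C3 pair.

12 to 10 and 11: the aryl–vinyl bond is cut. Olefination of a C6′ aldehyde with a 4-acetylbenzyl phosphonate carbanion was rejected: the same base would enolise the methyl ketone and invite aldol condensation with the aldehyde. A Heck reaction on the bromide avoids this and saves the steps needed to make aldehyde and phosphonate.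

10 to 9 to 7 (through 8): first C2′ is inverted on paper (trans to cis), then the C2′–C3′ bond is cut to a diaryl carbene and a benzylic ether C–H. This sets C3′ by catalyst control and leaves C2′ to thermodynamic correction. The demand is face selectivity at a carbene whose aryl ring has two ortho substituents.

7 to 4 and 5 (through 6): the bond from C3′ to the 3,5-dimethoxyphenyl ring is cut, giving a nitrile and an aryl Grignard reagent. The ketimine route avoids condensing hydrazine with a di-ortho-substituted benzophenone.

4 to 2 and 3, and 2 to 1: the two aryl C–O bonds ortho to the nitrile are cut. Sequential displacement of the two fluorines of 1 fixes the pattern of ring M (carbon between two oxygens, bromine para to it) without any regiochemical question.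

## Other disconnections considered

Alternative 1: The cut removes three bonds of ring M (C4′–C3a′, C7a′–C7′, C4′–C5′). The hub arene is then made last from cyclobutenone A2, which carries the finished ring A dihydrobenzofuran on its C3, and siloxyalkyne A3, which carries C3′ and C2′ as an open-chain pair. Forward, heating the two would give resorcinol monosilyl ether A1 by a Danheiser-type benzannulation (4π opening of A2, [2+2] addition to A3, second opening, 6π closure). Desilylation, ionisation-driven closure of the C7a′ phenol onto C2′ (trans by thermodynamic control) and methylation of the C4′ hydroxyl would follow.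
- In its favour: the annulation is an established reaction class, so on precedent it is better than the chosen key step. Its regiochemistry is fixed by the polarity of the partners, at least the equal of the aryne case. Ring P enters as a plain 4-methoxyphenyl ring, so no acetyl mask and no Baeyer–Villiger step are needed, which is better.
- Against it: the ring A dihydrobenzofuran with its C2/C3 pair must already exist in A2, so the problem the chosen step solves is only moved. A3 has a propargylic, benzylic C–H at C3′ that is prone to propargyl–allenyl isomerisation, and C3 in A2 sits at a vinylogously enolisable position under the thermal conditions.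
- Comparison: on structure the chosen plan builds only a heterocycle and buys every arene, whereas this plan builds an arene. On mechanism a neutral pericyclic cascade stands against a polar zwitterionic one (heat against fluoride, comparable mildness). On step economy two separately made chiral fragments and three post-annulation steps make it clearly longer than the twelve steps chosen.

Alternative 2: The cut is at O1–C2 and C2–C3, so C2 with ring P is delivered as a one-carbon unit to a ring A ortho-quinone methide. Forward, Cs2CO3 would eliminate toluenesulfinate from sulfone A5; the ylide of the chiral 4-methoxybenzyl sulfonium salt A6 would add to C3 and then be displaced by the phenoxide, giving A4 with a free C4 hydroxyl.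
- In its favour: stilbene and methyl ethers are already in place, so A4 is one deprotection from 22 and the end game is shorter than the chosen one (better). The 2-substituted resorcinol of A5 is symmetric, so the regiochemical question the aryne must answer does not arise (better). Conditions are mild and basic, which suits the acid-labile second unit (equal or better). The [4+1] annulation of quinone methides with sulfur ylides to trans-dihydrobenzofurans is a known reaction class (better on precedent for the ring closure).
- Against it: C3 arises from a planar quinone methide, so both C2 and C3 depend on the face selectivity of a semi-stabilised benzylic ylide in a conjugate addition; induction there is much less secure than in epoxidations with such ylides, and the C2′/C3′ pair is too remote to help. Making A5 needs a C–C bond at the carbon between the two hydroxyls of a 5-styrylresorcinol, the less favoured site for an electrophile, with free phenols and a stilbene present.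
- Comparison: structurally it forms the same heterocycle from the other side. Mechanistically both plans end in an ionic closure that favours trans, but the chosen plan takes its absolute configuration from a reagent-controlled epoxidation of a simple (E)-stilbene, the more dependable source. In step count the two are about equal once the synthesis of A5 is included.

Alternative 3: The cut is at C7a–C3a and C5–C4, so ring A is formed together with the dihydrofuran. Forward, heating pyrone A8 would bring about an intramolecular Diels–Alder reaction and loss of CO2 to give A7; in A8 a 3-alkoxy-5-bromo-2-pyrone is tied through O1–C2–C3 to an alkynyl pinacolboronate. Oxidation of the C–B bond, methylation, coupling at C6 and deprotection would follow.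
- In its favour: C2 and C3 are set beforehand on an open chain and only carried through, so the key step has no stereochemical task (better than the chosen step, which creates C3). The tether dictates regiochemistry (equal or better). The reaction needs no reagent. The boronate gives the C4 oxygen under mild oxidation and distinguishes it from all other oxygens (better for late differentiation). Ring P needs no mask.
- Against it: the anti C2/C3 pair of A8 includes a propargylic diarylmethine that isomerises easily. The C2–O bond to the hydroxypyrone must be made at a benzylic carbon bearing a 4-methoxyphenyl group without loss of configuration. Pyrone–alkyne cycloadditions need high temperatures, at which such a benzylic pyronyl ether may ionise or eliminate. Two extra steps follow the key step.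
- Comparison: on structure it constructs an arene that the chosen plan buys ready-made. On mechanism a concerted cycloaddition with certain regiochemistry stands against a stepwise ionic insertion with two regiochemical demands, a clear point for the alternative. On step economy the way to A8 is longer than that to 13 and the end game is one step longer, so the chosen plan is shorter overall.

Key step: step 9

Assumption: 1, 3, 5, 11, 14 and 20, both antipodes of the Shi ketone and both antipodes of Rh2(PTAD)4 are taken as purchasable.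
Assumption: the sense of induction of Rh2(PTAD)4 in step 4 can be established on the first run; whichever antipode is needed, nothing else changes.
Assumption: the face selectivity of the epoxidation in step 7 is taken to follow that of (E)-stilbene itself.

## Steps

Step 1
Reactants: 1 4-bromo-2,6-difluorobenzonitrile
Product: 2 4-bromo-2-fluoro-6-methoxybenzonitrile
Conditions: NaOMe (1.05 equiv), MeOH/THF, −10 → 20 °C
Reagents that add atoms: sodium methoxide, [Na+].[O-]C
Why: Nucleophilic aromatic substitution (SNAr): fluoride ortho to the nitrile is displaced much faster than the para bromide, and the first methoxy group deactivates the ring enough to stop at monosubstitution.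

Step 2
Reactants: 2 4-bromo-2-fluoro-6-methoxybenzonitrile; 3 2,4-dimethoxybenzyl alcohol
Product: 4 4-bromo-2-[(2,4-dimethoxybenzyl)oxy]-6-methoxybenzonitrile
Conditions: NaH, THF/DMF, 0 → 40 °C
Reagents that add atoms: none
Why: Second SNAr by the sodium alkoxide of 3 at the remaining ortho fluorine; the nitrile still activates this position, and bromide para to it is a much poorer leaving group in addition–elimination.

Step 3
Reactants: 4 4-bromo-2-[(2,4-dimethoxybenzyl)oxy]-6-methoxybenzonitrile; 5 3,5-dimethoxyphenylmagnesium chloride (THF solution)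
Product: 7 [(4-bromo-2-[(2,4-dimethoxybenzyl)oxy]-6-methoxyphenyl)(3,5-dimethoxyphenyl)methylidene]hydrazine, via ketimine 6 (not isolated)
Conditions: 5 (1.5 equiv), CuBr (5 mol%), THF, 60 °C; MeOH, 0 °C; then N2H4·H2O (10 equiv), AcOH, EtOH, 60 °C
Reagents that add atoms: hydrazine (as hydrate), NN
Why: Grignard addition to a nitrile stops at the magnesium ketiminate, so no over-addition occurs; the hindered N–H ketimine 6 then exchanges ammonia for hydrazine (transimination), which is easier than condensing hydrazine with the corresponding di-ortho-substituted benzophenone. The aryl bromide is inert to the arylmagnesium chloride at this temperature.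

Step 4
Reactants: 7 [(4-bromo-2-[(2,4-dimethoxybenzyl)oxy]-6-methoxyphenyl)(3,5-dimethoxyphenyl)methylidene]hydrazine
Product: 9 (2S,3R)-6-bromo-2-(2,4-dimethoxyphenyl)-3-(3,5-dimethoxyphenyl)-4-methoxy-2,3-dihydrobenzofuran (cis), via diaryldiazomethane 8 (not isolated)
Conditions: MnO2 (8 equiv), CH2Cl2, 0 °C; filtration; Rh2(PTAD)4 (1 mol%, the antipode that furnishes the 2S,3R product), CH2Cl2, −20 → 0 °C
Reagents that add atoms: none
Why: MnO2 dehydrogenates the hydrazone to the donor/donor diazo compound 8, whose dirhodium carbene inserts into the electron-rich benzylic C–H bond of the ortho ether (intramolecular 1,5 C–H insertion) and closes the dihydrofuran ring. The chiral carboxylate ligands select the carbene face and so set C3′, and the concerted, hydride-transfer-like insertion gives the cis C2′/C3′ pair; insertion into a methoxy C–H bond is much slower than into the doubly activated benzylic position.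

Step 5
Reactants: 9 (2S,3R)-6-bromo-2-(2,4-dimethoxyphenyl)-3-(3,5-dimethoxyphenyl)-4-methoxy-2,3-dihydrobenzofuran
Product: 10 (2R,3R)-6-bromo-2-(2,4-dimethoxyphenyl)-3-(3,5-dimethoxyphenyl)-4-methoxy-2,3-dihydrobenzofuran (trans)
Conditions: TFA (1 equiv), CH2Cl2, 0 °C
Reagents that add atoms: none
Why: Acid-mediated epimerisation: reversible ionisation of the C2′–O1′ bond to a benzylic cation stabilised by the 2,4-dimethoxyphenyl ring and re-closure under thermodynamic control should give the trans isomer, while C3′, which cannot ionise, keeps the configuration set in step 4.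

Step 6
Reactants: 10 (2R,3R)-6-bromo-2-(2,4-dimethoxyphenyl)-3-(3,5-dimethoxyphenyl)-4-methoxy-2,3-dihydrobenzofuran; 11 4-vinylacetophenone [1-(4-ethenylphenyl)ethanone]
Product: 12 1-(4-{(E)-2-[(2R,3R)-2-(2,4-dimethoxyphenyl)-3-(3,5-dimethoxyphenyl)-4-methoxy-2,3-dihydrobenzofuran-6-yl]ethenyl}phenyl)ethanone
Conditions: 11 (1.5 equiv), Pd(OAc)2 (5 mol%), P(o-tol)3 (10 mol%), Et3N, DMF, 100 °C
Reagents that add atoms: none
Why: Mizoroki–Heck reaction of the aryl bromide with an electron-poor styrene should give the linear (E)-stilbene by syn insertion and syn β-hydride elimination; the amine base leaves the acid-labile C2′–O bond and the methyl ketone untouched, and no carbanion is formed that could start an aldol reaction.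

Step 7
Reactants: 12 1-(4-{(E)-2-[(2R,3R)-2-(2,4-dimethoxyphenyl)-3-(3,5-dimethoxyphenyl)-4-methoxy-2,3-dihydrobenzofuran-6-yl]ethenyl}phenyl)ethanone
Product: 13 1-(4-{(2S,3S)-3-[(2R,3R)-2-(2,4-dimethoxyphenyl)-3-(3,5-dimethoxyphenyl)-4-methoxy-2,3-dihydrobenzofuran-6-yl]oxiran-2-yl}phenyl)ethanone
Conditions: Shi ketone of the L-fructose series (30 mol%), Oxone (2KHSO5·KHSO4·K2SO4), K2CO3, n-Bu4NHSO4, MeCN/dimethoxymethane/aq. Na2B4O7–Na2EDTA buffer (pH 10.5), 0 °C
Reagents that add atoms: Oxone, active component potassium peroxymonosulfate KHSO5, [K+].[O-]S(=O)(=O)OO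
Why: Shi epoxidation: the chiral dioxirane formed from the ketone and Oxone transfers oxygen to one face of the trans-disubstituted alkene through a spiro transition state, so the oxirane configuration is set by the reagent and not by the remote C2′/C3′ centres. The L-series ketone is specified because the D-fructose-derived ketone gives (R,R) oxiranes from (E)-stilbenes, which would end in the mirror-image C2/C3 pair; the basic buffer protects the acid-labile ether and keeps the aryl ketone from Baeyer–Villiger oxidation.

Step 8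
Reactants: 14 3-methoxy-2-(trimethylsilyl)phenyl trifluoromethanesulfonate
Product: 16 5-bromo-3-methoxy-2-(trimethylsilyl)phenyl trifluoromethanesulfonate, via pinacol boronate 15 (not isolated)
Conditions: [Ir(OMe)(cod)]2 (1.5 mol%), 4,4′-di-tert-butyl-2,2′-bipyridine (3 mol%), B2pin2, cyclohexane, 80 °C; evaporation; CuBr2 (3 equiv), MeOH/H2O, 80 °C
Reagents that add atoms: copper dibromide CuBr2, [Cu+2].[Br-].[Br-]; bis(pinacolato)diboron, CC1(C)OB(OC1(C)C)B1OC(C)(C)C(C)(C)O1 (its boryl group is carried only by 15)
Why: Iridium-catalysed C–H borylation is sterically controlled and on a 1,2,3-trisubstituted benzene takes the only C–H bond without an ortho neighbour (C5); copper-mediated bromodeboronation of crude 15 then puts bromine on the same carbon. Aryl triflate and arylsilane are expected to tolerate both operations.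

Step 9
Reactants: 13 1-(4-{(2S,3S)-3-[(2R,3R)-2-(2,4-dimethoxyphenyl)-3-(3,5-dimethoxyphenyl)-4-methoxy-2,3-dihydrobenzofuran-6-yl]oxiran-2-yl}phenyl)ethanone; 16 5-bromo-3-methoxy-2-(trimethylsilyl)phenyl trifluoromethanesulfonate
Product: 17 1-(4-{(2R,3R)-6-bromo-3-[(2R,3R)-2-(2,4-dimethoxyphenyl)-3-(3,5-dimethoxyphenyl)-4-methoxy-2,3-dihydrobenzofuran-6-yl]-4-methoxy-2,3-dihydrobenzofuran-2-yl}phenyl)ethanone
Conditions: 16 (2.5 equiv, added over 6 h), CsF (5 equiv), MeCN/toluene (1:4), 50 °C
Reagents that add atoms: none
Why: Proposed new method: fluoride removes the silyl group of 16 with loss of triflate to give 3-methoxy-5-bromobenzyne, whose distortion by the inductively withdrawing methoxy group directs the oxirane oxygen of 13 to the aryne carbon remote from it (future C7a), so that the aryl anion develops at C3a beside C4–OMe. The resulting O-aryl oxiranium zwitterion cannot close by backside displacement within a five-membered array and must ionise; heterolysis is expected at C3–O because a cation at C2 would be destabilised by the para-acetyl group, whereas the ring M aryl, oxygenated only meta to C3, is roughly neutral. The benzylic cation and the adjacent aryl anion then recombine to form C3–C3a, a five-membered closure of 5-exo-trig type in which the cationic π system (C3 with ring M) lies outside the new ring. The closest known reaction type is the insertion of arynes into the C–O bond of monoaryl epoxides to give 2,3-dihydrobenzofurans; the new element is a 2,3-diaryl oxirane with a regiochemical demand on both partners. C2 keeps its configuration because its C–O bond is never broken, and the new C3 centre is set trans to the C2 aryl group because the anion reaches the cation in the rotamer that holds ring M anti to that group, which is also the more stable arrangement. Three selectivities are needed: aryne regiochemistry (secured by the 3-methoxy group), site of oxirane cleavage (secured by the acetyl group), and preference for the oxirane oxygen over ether and ketone oxygens (helped by strain release on ring opening, which makes this capture irreversible, and by excess 16). The toluene-rich medium keeps the fluoride concentration and thus the stationary aryne concentration low and limits protonation of the aryl anion by acetonitrile.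

Step 10
Reactants: 17 1-(4-{(2R,3R)-6-bromo-3-[(2R,3R)-2-(2,4-dimethoxyphenyl)-3-(3,5-dimethoxyphenyl)-4-methoxy-2,3-dihydrobenzofuran-6-yl]-4-methoxy-2,3-dihydrobenzofuran-2-yl}phenyl)ethanone
Product: 19 4-{(2R,3R)-6-bromo-3-[(2R,3R)-2-(2,4-dimethoxyphenyl)-3-(3,5-dimethoxyphenyl)-4-methoxy-2,3-dihydrobenzofuran-6-yl]-4-methoxy-2,3-dihydrobenzofuran-2-yl}phenol, via aryl acetate 18 (not isolated)
Conditions: mCPBA (2.5 equiv), NaHCO3, CH2Cl2, 25–40 °C; aq. Na2S2O3 wash; then K2CO3 (0.3 equiv), MeOH/THF, 0 °C
Reagents that add atoms: meta-chloroperoxybenzoic acid, OOC(=O)c1cccc(Cl)c1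
Why: Baeyer–Villiger oxidation: in the Criegee adduct the aryl group migrates in preference to methyl, giving aryl acetate 18, which methanol transesterifies under mild base to the phenol; C2 is not touched. The NaHCO3 buffer avoids acid-induced ionisation of the benzylic ethers, and the alkene that would compete for the peracid is not yet present.

Step 11
Reactants: 19 4-{(2R,3R)-6-bromo-3-[(2R,3R)-2-(2,4-dimethoxyphenyl)-3-(3,5-dimethoxyphenyl)-4-methoxy-2,3-dihydrobenzofuran-6-yl]-4-methoxy-2,3-dihydrobenzofuran-2-yl}phenol; 20 (E)-2-(4-methoxyphenyl)vinylboronic acid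
Product: 21 4-{(2R,3R)-3-[(2R,3R)-2-(2,4-dimethoxyphenyl)-3-(3,5-dimethoxyphenyl)-4-methoxy-2,3-dihydrobenzofuran-6-yl]-4-methoxy-6-[(E)-2-(4-methoxyphenyl)ethenyl]-2,3-dihydrobenzofuran-2-yl}phenol
Conditions: 20 (1.5 equiv), Pd(dppf)Cl2 (5 mol%), K2CO3, 1,4-dioxane/H2O, 80 °C
Reagents that add atoms: none
Why: Suzuki–Miyaura coupling at the only carbon–halogen bond transfers the alkenyl group with retention of its (E) geometry and, unlike a Heck reaction with an electron-rich styrene, cannot give the 1,1-diarylethene isomer; the free phenol is tolerated under aqueous carbonate.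

Step 12
Reactants: 21 4-{(2R,3R)-3-[(2R,3R)-2-(2,4-dimethoxyphenyl)-3-(3,5-dimethoxyphenyl)-4-methoxy-2,3-dihydrobenzofuran-6-yl]-4-methoxy-6-[(E)-2-(4-methoxyphenyl)ethenyl]-2,3-dihydrobenzofuran-2-yl}phenol
Product: 22 (2R,3R)-3-[(2R,3R)-2-(2,4-dihydroxyphenyl)-3-(3,5-dihydroxyphenyl)-4-hydroxy-2,3-dihydrobenzofuran-6-yl]-2-(4-hydroxyphenyl)-6-[(E)-2-(4-hydroxyphenyl)ethenyl]-2,3-dihydrobenzofuran-4-ol (CNP0118407.2)
Conditions: BBr3 (20 equiv), CH2Cl2, −78 → 0 °C; MeOH, then aq. NaHCO3
Reagents that add atoms: none
Why: Lewis-acid cleavage of aryl methyl ethers: each ether oxygen is complexed by boron and the methyl group is removed by bromide in an SN2 step, so no bond to a stereocentre is broken. Low temperature limits ionisation of the C2–O1 and C2′–O1′ bonds, and if these open reversibly they should re-close to the trans arrangement already present.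

## Compound list

1 | 4-bromo-2,6-difluorobenzonitrile | N#Cc1c(F)cc(Br)cc1F | starting material
2 | 4-bromo-2-fluoro-6-methoxybenzonitrile | N#Cc1c(F)cc(Br)cc1OC | intermediate
3 | 2,4-dimethoxybenzyl alcohol | OCc1ccc(OC)cc1OC | starting material
4 | 4-bromo-2-[(2,4-dimethoxybenzyl)oxy]-6-methoxybenzonitrile | N#Cc1c(OC)cc(Br)cc1OCc1ccc(OC)cc1OC | intermediate
5 | 3,5-dimethoxyphenylmagnesium chloride | COc1cc(OC)cc([Mg]Cl)c1 | starting material
6 | (4-bromo-2-[(2,4-dimethoxybenzyl)oxy]-6-methoxyphenyl)(3,5-dimethoxyphenyl)methanimine | N=C(c1cc(OC)cc(OC)c1)c1c(OC)cc(Br)cc1OCc1ccc(OC)cc1OC | intermediate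
7 | [(4-bromo-2-[(2,4-dimethoxybenzyl)oxy]-6-methoxyphenyl)(3,5-dimethoxyphenyl)methylidene]hydrazine | NN=C(c1cc(OC)cc(OC)c1)c1c(OC)cc(Br)cc1OCc1ccc(OC)cc1OC | intermediate
8 | 5-bromo-2-[diazo(3,5-dimethoxyphenyl)methyl]-1-[(2,4-dimethoxybenzyl)oxy]-3-methoxybenzene | [N-]=[N+]=C(c1cc(OC)cc(OC)c1)c1c(OC)cc(Br)cc1OCc1ccc(OC)cc1OC | intermediate
9 | (2S,3R)-6-bromo-2-(2,4-dimethoxyphenyl)-3-(3,5-dimethoxyphenyl)-4-methoxy-2,3-dihydrobenzofuran | Brc1cc(OC)c2c(c1)O[C@H](c1ccc(OC)cc1OC)[C@@H]2c1cc(OC)cc(OC)c1 | intermediate
10 | (2R,3R)-6-bromo-2-(2,4-dimethoxyphenyl)-3-(3,5-dimethoxyphenyl)-4-methoxy-2,3-dihydrobenzofuran | Brc1cc(OC)c2c(c1)O[C@@H](c1ccc(OC)cc1OC)[C@@H]2c1cc(OC)cc(OC)c1 | intermediate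
11 | 4-vinylacetophenone | C=Cc1ccc(C(C)=O)cc1 | starting material
12 | 1-(4-{(E)-2-[(2R,3R)-2-(2,4-dimethoxyphenyl)-3-(3,5-dimethoxyphenyl)-4-methoxy-2,3-dihydrobenzofuran-6-yl]ethenyl}phenyl)ethanone | CC(=O)c1ccc(/C=C/c2cc(OC)c3c(c2)O[C@@H](c2ccc(OC)cc2OC)[C@@H]3c2cc(OC)cc(OC)c2)cc1 | intermediate
13 | 1-(4-{(2S,3S)-3-[(2R,3R)-2-(2,4-dimethoxyphenyl)-3-(3,5-dimethoxyphenyl)-4-methoxy-2,3-dihydrobenzofuran-6-yl]oxiran-2-yl}phenyl)ethanone | O1[C@@H](c2ccc(C(C)=O)cc2)[C@@H]1c1cc(OC)c2c(c1)O[C@@H](c1ccc(OC)cc1OC)[C@@H]2c1cc(OC)cc(OC)c1 | intermediate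
14 | 3-methoxy-2-(trimethylsilyl)phenyl trifluoromethanesulfonate | COc1cccc(OS(=O)(=O)C(F)(F)F)c1[Si](C)(C)C | starting material
15 | 3-methoxy-5-(4,4,5,5-tetramethyl-1,3,2-dioxaborolan-2-yl)-2-(trimethylsilyl)phenyl trifluoromethanesulfonate | COc1cc(B2OC(C)(C)C(C)(C)O2)cc(OS(=O)(=O)C(F)(F)F)c1[Si](C)(C)C | intermediate
16 | 5-bromo-3-methoxy-2-(trimethylsilyl)phenyl trifluoromethanesulfonate | COc1cc(Br)cc(OS(=O)(=O)C(F)(F)F)c1[Si](C)(C)C | intermediate
17 | 1-(4-{(2R,3R)-6-bromo-3-[(2R,3R)-2-(2,4-dimethoxyphenyl)-3-(3,5-dimethoxyphenyl)-4-methoxy-2,3-dihydrobenzofuran-6-yl]-4-methoxy-2,3-dihydrobenzofuran-2-yl}phenyl)ethanone | Brc1cc(OC)c2c(c1)O[C@@H](c1ccc(C(C)=O)cc1)[C@@H]2c1cc(OC)c2c(c1)O[C@@H](c1ccc(OC)cc1OC)[C@@H]2c1cc(OC)cc(OC)c1 | intermediate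
18 | 4-{(2R,3R)-6-bromo-3-[(2R,3R)-2-(2,4-dimethoxyphenyl)-3-(3,5-dimethoxyphenyl)-4-methoxy-2,3-dihydrobenzofuran-6-yl]-4-methoxy-2,3-dihydrobenzofuran-2-yl}phenyl acetate | Brc1cc(OC)c2c(c1)O[C@@H](c1ccc(OC(C)=O)cc1)[C@@H]2c1cc(OC)c2c(c1)O[C@@H](c1ccc(OC)cc1OC)[C@@H]2c1cc(OC)cc(OC)c1 | intermediate
19 | 4-{(2R,3R)-6-bromo-3-[(2R,3R)-2-(2,4-dimethoxyphenyl)-3-(3,5-dimethoxyphenyl)-4-methoxy-2,3-dihydrobenzofuran-6-yl]-4-methoxy-2,3-dihydrobenzofuran-2-yl}phenol | Brc1cc(OC)c2c(c1)O[C@@H](c1ccc(O)cc1)[C@@H]2c1cc(OC)c2c(c1)O[C@@H](c1ccc(OC)cc1OC)[C@@H]2c1cc(OC)cc(OC)c1 | intermediate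
20 | (E)-2-(4-methoxyphenyl)vinylboronic acid | COc1ccc(/C=C/B(O)O)cc1 | starting material
21 | 4-{(2R,3R)-3-[(2R,3R)-2-(2,4-dimethoxyphenyl)-3-(3,5-dimethoxyphenyl)-4-methoxy-2,3-dihydrobenzofuran-6-yl]-4-methoxy-6-[(E)-2-(4-methoxyphenyl)ethenyl]-2,3-dihydrobenzofuran-2-yl}phenol | COc1ccc(/C=C/c2cc(OC)c3c(c2)O[C@@H](c2ccc(O)cc2)[C@@H]3c2cc(OC)c3c(c2)O[C@@H](c2ccc(OC)cc2OC)[C@@H]3c2cc(OC)cc(OC)c2)cc1 | intermediate
22 | (2R,3R)-3-[(2R,3R)-2-(2,4-dihydroxyphenyl)-3-(3,5-dihydroxyphenyl)-4-hydroxy-2,3-dihydrobenzofuran-6-yl]-2-(4-hydroxyphenyl)-6-[(E)-2-(4-hydroxyphenyl)ethenyl]-2,3-dihydrobenzofuran-4-ol | Oc1ccc(/C=C/c2cc(O)c3c(c2)O[C@@H](c2ccc(O)cc2)[C@@H]3c2cc(O)c3c(c2)O[C@@H](c2ccc(O)cc2O)[C@@H]3c2cc(O)cc(O)c2)cc1 | target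

## Step count and least certain steps

Total: 12 steps. Longest linear sequence: 11 steps (steps 1–7 and 9–12, from 1 to 22); step 8 is a one-step side branch.

Step 9 (key step, proposed new method). Capture of the aryne by the weakly nucleophilic oxirane oxygen may be too slow against aryne self-consumption or attack by ketone and ether oxygens. The oxiranium may open in part at C2–O, since the bias rests on the acetyl group alone. The cation may undergo a Meinwald-type hydride shift before it meets the aryl anion, or the anion may be protonated by the medium. Fallback (known chemistry, no aryne): the ring A unit is built by repeating the ketimine/hydrazone/carbene-insertion sequence of steps 2–5. It sets out from 2 and 10.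
- 2 is etherified with 4-methoxybenzyl alcohol (NaH, THF) to 4-bromo-2-methoxy-6-[(4-methoxybenzyl)oxy]benzonitrile F1.
- 10 is converted with magnesium (THF, 40 °C, no lithium salt) into its arylmagnesium bromide F2, which adds to F1 (CuBr cat., 60 °C) to give the ketimine F3; exchange with hydrazine gives the hydrazone F4.
- MnO2 gives the diazo compound F5, and Rh2(PTAD)4 (whichever enantiomer sets C3 as R) gives the cis-dihydrobenzofuran F6; TFA epimerises it to the trans compound F7, the methyl ether of 19.
- Suzuki–Miyaura coupling of F7 with 20 gives the octamethyl ether F8, and BBr3 converts F8 into 22, where the fallback rejoins the route.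

Step 3. Addition to the hindered, electron-rich nitrile may be slow, and displacement of an ortho alkoxy group or halogen–magnesium exchange at the C–Br bond may compete. Fallback from 4: reduction with i-Bu2AlH (toluene, −78 °C, mild aqueous hydrolysis) gives the aldehyde 4-bromo-2-[(2,4-dimethoxybenzyl)oxy]-6-methoxybenzaldehyde F9. Addition of 5 at −78 °C gives the diaryl carbinol F10, and MnO2 oxidises it to the benzophenone F11. Forced condensation with hydrazine hydrate (AcOH, n-butanol, 110 °C) returns to the route at 7.

Step 4. Face selection at the carbene may be insufficient because the second ortho substituent twists the carbene-bearing ring, and the sense of induction is not assigned in advance. Fallback from 7: MnO2 and achiral Rh2(OAc)4 give racemic cis material, that is 9 together with its enantiomer (2R,3S)-6-bromo-2-(2,4-dimethoxyphenyl)-3-(3,5-dimethoxyphenyl)-4-methoxy-2,3-dihydrobenzofuran F12. TFA converts the mixture into 10 and its enantiomer (2S,3S)-6-bromo-2-(2,4-dimethoxyphenyl)-3-(3,5-dimethoxyphenyl)-4-methoxy-2,3-dihydrobenzofuran F13. Preparative chromatography on a chiral stationary phase separates them, and the fallback returns to the route at 10.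

Step 10. Ring hydroxylation of the dimethoxyarene rings by the peracid may compete with a slow Baeyer–Villiger reaction at an aryl ketone whose migrating ring is not activated. Fallback from 10, with ring P masked as an aryl triflate so that no oxidation is needed:
- Heck reaction of 10 with 4-acetoxystyrene gives the stilbene acetate F14; K2CO3/MeOH gives the stilbene phenol F15; PhNTf2/Et3N gives the stilbene triflate F16.
- Shi epoxidation with the L-series ketone gives the oxirane F17, and insertion of the aryne from 16 as in step 9 gives the bromo triflate F18.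
- Et4NOH in dioxane cleaves the triflate and returns to the route at 19.
- The triflate is a weaker acceptor than acetyl, so the regiochemical margin of the insertion would be smaller in this series.

Step 12. The C2′–O1′ and C2–O1 bonds may ionise under the Lewis acid and be trapped irreversibly or eliminate, the oxygenated stilbene may degrade under the acid, and cleavage of seven ethers may stay incomplete, giving mixtures of polyphenols that are hard to separate. Fallback from 19, which moves the Lewis-acid step ahead of the stilbene and ends with a mild deprotection: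
- BBr3 gives the heptaphenol bromide F19, and Ac2O/pyridine gives the heptaacetate F20, which can be purified.
- Heck reaction of F20 with 4-acetoxystyrene (Pd(OAc)2, P(o-tol)3, Et3N, DMF, 90 °C) gives the octaacetate F21.
- K2CO3 in MeOH at 0 °C removes the acetates and returns to the route at 22.

## Further compounds

F1 | step 9 | 4-bromo-2-methoxy-6-[(4-methoxybenzyl)oxy]benzonitrile | N#Cc1c(OC)cc(Br)cc1OCc1ccc(OC)cc1
F2 | step 9 | [(2R,3R)-2-(2,4-dimethoxyphenyl)-3-(3,5-dimethoxyphenyl)-4-methoxy-2,3-dihydrobenzofuran-6-yl]magnesium bromide | Br[Mg]c1cc(OC)c2c(c1)O[C@@H](c1ccc(OC)cc1OC)[C@@H]2c1cc(OC)cc(OC)c1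
F3 | step 9 | {4-bromo-2-methoxy-6-[(4-methoxybenzyl)oxy]phenyl}[(2R,3R)-2-(2,4-dimethoxyphenyl)-3-(3,5-dimethoxyphenyl)-4-methoxy-2,3-dihydrobenzofuran-6-yl]methanimine | N=C(c1cc(OC)c2c(c1)O[C@@H](c1ccc(OC)cc1OC)[C@@H]2c1cc(OC)cc(OC)c1)c1c(OC)cc(Br)cc1OCc1ccc(OC)cc1
F4 | step 9 | hydrazone of the ketimine F3 | NN=C(c1cc(OC)c2c(c1)O[C@@H](c1ccc(OC)cc1OC)[C@@H]2c1cc(OC)cc(OC)c1)c1c(OC)cc(Br)cc1OCc1ccc(OC)cc1
F5 | step 9 | diazo compound from F4 | [N-]=[N+]=C(c1cc(OC)c2c(c1)O[C@@H](c1ccc(OC)cc1OC)[C@@H]2c1cc(OC)cc(OC)c1)c1c(OC)cc(Br)cc1OCc1ccc(OC)cc1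
F6 | step 9 | (2S,3R)-6-bromo-3-[(2R,3R)-2-(2,4-dimethoxyphenyl)-3-(3,5-dimethoxyphenyl)-4-methoxy-2,3-dihydrobenzofuran-6-yl]-4-methoxy-2-(4-methoxyphenyl)-2,3-dihydrobenzofuran | Brc1cc(OC)c2c(c1)O[C@H](c1ccc(OC)cc1)[C@@H]2c1cc(OC)c2c(c1)O[C@@H](c1ccc(OC)cc1OC)[C@@H]2c1cc(OC)cc(OC)c1
F7 | step 9 | (2R,3R)-6-bromo-3-[(2R,3R)-2-(2,4-dimethoxyphenyl)-3-(3,5-dimethoxyphenyl)-4-methoxy-2,3-dihydrobenzofuran-6-yl]-4-methoxy-2-(4-methoxyphenyl)-2,3-dihydrobenzofuran | Brc1cc(OC)c2c(c1)O[C@@H](c1ccc(OC)cc1)[C@@H]2c1cc(OC)c2c(c1)O[C@@H](c1ccc(OC)cc1OC)[C@@H]2c1cc(OC)cc(OC)c1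
F8 | step 9 | octamethyl ether of 22 | COc1ccc(/C=C/c2cc(OC)c3c(c2)O[C@@H](c2ccc(OC)cc2)[C@@H]3c2cc(OC)c3c(c2)O[C@@H](c2ccc(OC)cc2OC)[C@@H]3c2cc(OC)cc(OC)c2)cc1
F9 | step 3 | 4-bromo-2-[(2,4-dimethoxybenzyl)oxy]-6-methoxybenzaldehyde | O=Cc1c(OC)cc(Br)cc1OCc1ccc(OC)cc1OC
F10 | step 3 | (4-bromo-2-[(2,4-dimethoxybenzyl)oxy]-6-methoxyphenyl)(3,5-dimethoxyphenyl)methanol (racemic) | OC(c1cc(OC)cc(OC)c1)c1c(OC)cc(Br)cc1OCc1ccc(OC)cc1OC
F11 | step 3 | (4-bromo-2-[(2,4-dimethoxybenzyl)oxy]-6-methoxyphenyl)(3,5-dimethoxyphenyl)methanone | O=C(c1cc(OC)cc(OC)c1)c1c(OC)cc(Br)cc1OCc1ccc(OC)cc1OC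
F12 | step 4 | (2R,3S)-6-bromo-2-(2,4-dimethoxyphenyl)-3-(3,5-dimethoxyphenyl)-4-methoxy-2,3-dihydrobenzofuran | Brc1cc(OC)c2c(c1)O[C@@H](c1ccc(OC)cc1OC)[C@H]2c1cc(OC)cc(OC)c1
F13 | step 4 | (2S,3S)-6-bromo-2-(2,4-dimethoxyphenyl)-3-(3,5-dimethoxyphenyl)-4-methoxy-2,3-dihydrobenzofuran | Brc1cc(OC)c2c(c1)O[C@H](c1ccc(OC)cc1OC)[C@H]2c1cc(OC)cc(OC)c1
F14 | step 10 | 4-{(E)-2-[(2R,3R)-2-(2,4-dimethoxyphenyl)-3-(3,5-dimethoxyphenyl)-4-methoxy-2,3-dihydrobenzofuran-6-yl]ethenyl}phenyl acetate | CC(=O)Oc1ccc(/C=C/c2cc(OC)c3c(c2)O[C@@H](c2ccc(OC)cc2OC)[C@@H]3c2cc(OC)cc(OC)c2)cc1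
F15 | step 10 | 4-{(E)-2-[(2R,3R)-2-(2,4-dimethoxyphenyl)-3-(3,5-dimethoxyphenyl)-4-methoxy-2,3-dihydrobenzofuran-6-yl]ethenyl}phenol | Oc1ccc(/C=C/c2cc(OC)c3c(c2)O[C@@H](c2ccc(OC)cc2OC)[C@@H]3c2cc(OC)cc(OC)c2)cc1
F16 | step 10 | 4-{(E)-2-[(2R,3R)-2-(2,4-dimethoxyphenyl)-3-(3,5-dimethoxyphenyl)-4-methoxy-2,3-dihydrobenzofuran-6-yl]ethenyl}phenyl trifluoromethanesulfonate | FC(F)(F)S(=O)(=O)Oc1ccc(/C=C/c2cc(OC)c3c(c2)O[C@@H](c2ccc(OC)cc2OC)[C@@H]3c2cc(OC)cc(OC)c2)cc1
F17 | step 10 | 4-{(2S,3S)-3-[(2R,3R)-2-(2,4-dimethoxyphenyl)-3-(3,5-dimethoxyphenyl)-4-methoxy-2,3-dihydrobenzofuran-6-yl]oxiran-2-yl}phenyl trifluoromethanesulfonate | O1[C@@H](c2ccc(OS(=O)(=O)C(F)(F)F)cc2)[C@@H]1c1cc(OC)c2c(c1)O[C@@H](c1ccc(OC)cc1OC)[C@@H]2c1cc(OC)cc(OC)c1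
F18 | step 10 | 4-{(2R,3R)-6-bromo-3-[(2R,3R)-2-(2,4-dimethoxyphenyl)-3-(3,5-dimethoxyphenyl)-4-methoxy-2,3-dihydrobenzofuran-6-yl]-4-methoxy-2,3-dihydrobenzofuran-2-yl}phenyl trifluoromethanesulfonate | Brc1cc(OC)c2c(c1)O[C@@H](c1ccc(OS(=O)(=O)C(F)(F)F)cc1)[C@@H]2c1cc(OC)c2c(c1)O[C@@H](c1ccc(OC)cc1OC)[C@@H]2c1cc(OC)cc(OC)c1
F19 | step 12 | (2R,3R)-6-bromo-3-[(2R,3R)-2-(2,4-dihydroxyphenyl)-3-(3,5-dihydroxyphenyl)-4-hydroxy-2,3-dihydrobenzofuran-6-yl]-2-(4-hydroxyphenyl)-2,3-dihydrobenzofuran-4-ol | Brc1cc(O)c2c(c1)O[C@@H](c1ccc(O)cc1)[C@@H]2c1cc(O)c2c(c1)O[C@@H](c1ccc(O)cc1O)[C@@H]2c1cc(O)cc(O)c1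
F20 | step 12 | heptaacetate of F19 | Brc1cc(OC(C)=O)c2c(c1)O[C@@H](c1ccc(OC(C)=O)cc1)[C@@H]2c1cc(OC(C)=O)c2c(c1)O[C@@H](c1ccc(OC(C)=O)cc1OC(C)=O)[C@@H]2c1cc(OC(C)=O)cc(OC(C)=O)c1
F21 | step 12 | octaacetate of 22 | CC(=O)Oc1ccc(/C=C/c2cc(OC(C)=O)c3c(c2)O[C@@H](c2ccc(OC(C)=O)cc2)[C@@H]3c2cc(OC(C)=O)c3c(c2)O[C@@H](c2ccc(OC(C)=O)cc2OC(C)=O)[C@@H]3c2cc(OC(C)=O)cc(OC(C)=O)c2)cc1
A1 | alternative 1 | ring M resorcinol monosilyl ether joining both halves, second dihydrofuran still open | Brc1cc(OC)c2c(c1)O[C@@H](c1ccc(OC)cc1)[C@@H]2c1cc(O)c([C@@H](c2cc(OC)cc(OC)c2)[C@@H](O[Si](C)(C)C(C)(C)C)c2ccc(OC)cc2OC)c(O[Si](C(C)C)(C(C)C)C(C)C)c1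
A2 | alternative 1 | 3-[(2R,3R)-6-bromo-4-methoxy-2-(4-methoxyphenyl)-2,3-dihydrobenzofuran-3-yl]cyclobut-2-en-1-one | Brc1cc(OC)c2c(c1)O[C@@H](c1ccc(OC)cc1)[C@@H]2C1=CC(=O)C1
A3 | alternative 1 | triisopropylsilyl ynol ether bearing the open-chain C3′/C2′ pair with C2′ tert-butyldimethylsilyl ether | CC(C)[Si](C(C)C)(C(C)C)OC#C[C@@H](c1cc(OC)cc(OC)c1)[C@@H](O[Si](C)(C)C(C)(C)C)c1ccc(OC)cc1OC
A4 | alternative 2 | heptamethyl ether of 22 with free C4 hydroxyl | COc1ccc(/C=C/c2cc(O)c3c(c2)O[C@@H](c2ccc(OC)cc2)[C@@H]3c2cc(OC)c3c(c2)O[C@@H](c2ccc(OC)cc2OC)[C@@H]3c2cc(OC)cc(OC)c2)cc1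
A5 | alternative 2 | 2-substituted 5-styrylresorcinol sulfone (either epimer at the sulfonyl-bearing carbon) | COc1ccc(/C=C/c2cc(O)c(C(c3cc(OC)c4c(c3)O[C@@H](c3ccc(OC)cc3OC)[C@@H]4c3cc(OC)cc(OC)c3)S(=O)(=O)c3ccc(C)cc3)c(O)c2)cc1
A6 | alternative 2 | (2R,5R)-1-(4-methoxybenzyl)-2,5-dimethylthiolan-1-ium trifluoromethanesulfonate (or its antipode, whichever matches) | C[C@@H]1CC[C@@H](C)[S+]1Cc1ccc(OC)cc1.[O-]S(=O)(=O)C(F)(F)F
A7 | alternative 3 | bis(dihydrobenzofuran) with C4 pinacolboronate and C6 bromide on ring A | Brc1cc(B3OC(C)(C)C(C)(C)O3)c2c(c1)O[C@@H](c1ccc(OC)cc1)[C@@H]2c1cc(OC)c2c(c1)O[C@@H](c1ccc(OC)cc1OC)[C@@H]2c1cc(OC)cc(OC)c1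
A8 | alternative 3 | 5-bromo-2-pyron-3-yl ether tethered through O1–C2–C3 to an alkynyl pinacolboronate | O=C1OC=C(Br)C=C1O[C@@H](c1ccc(OC)cc1)[C@@H](C#CB1OC(C)(C)C(C)(C)O1)c1cc(OC)c2c(c1)O[C@@H](c1ccc(OC)cc1OC)[C@@H]2c1cc(OC)cc(OC)c1
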